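**Retrosynthetic overview**
1. Last bond: the C3–O ester, made by Steglich coupling of bicyclic diol acetate 14 with (2E,4E,6R)-acid 22; 22 comes from tiglic acid (asymmetric hydrogenation, Wittig, Horner–Wadsworth–Emmons).
2. C7 carbinol and its C3 side group: 1,2-addition of a 2-lithioallyl alkoxide to a C7 ketone whose C8 carbonyl is masked as a dienol methyl ether (9); DDQ then unveils the 1,9-dien-8-one.
3. C3–OH and C4–H: anti-Markovnikov syn hydration of the C3=C4 alkene of bicyclic enone 5, with face control by the C5 methyl.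
4. Enone 5: organocatalytic asymmetric deconjugative Robinson annulation of 2,3-dimethylcyclohexenone (through its β,γ-isomer 2) with methyl vinyl ketone; this sets C5.
5. Ring order: ring B is the starting cyclohexenone; ring A is annulated onto it in step 2; no further ring is formed.

Assumption: ring carbons are labelled C1–C10 in the eremophilane manner (C8 ketone, C9=C10 and C1=C2 alkenes, C3 acyloxy carbon, C4 and C5 methyl-bearing carbons, C6 the CH2, C7 the carbinol; ring A = C5 to C10, ring B = C1 to C5 plus C10; side-chain atoms are primed), and every compound called a starting material is taken to be purchasable.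

**Route**

Step 1
Reactants: 1 2,3-dimethylcyclohex-2-en-1-one
Product: 2 rac-2,3-dimethylcyclohex-3-en-1-one
Conditions: KOtBu (1.2 equiv), THF/t-BuOH, 0 °C; inverse quench into AcOH/THF, −78 °C
Reagents that add atoms: none
Why: thermodynamic γ-deprotonation gives the extended potassium dienolate and kinetic α-protonation delivers the β,γ-unsaturated ketone (deconjugative protonation of an enone); 2 is racemic and configurationally labile and its stereocentre is erased again in the dienolate of step 2, so no stereochemical information is fixed here.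

Step 2
Reactants: 2 rac-2,3-dimethylcyclohex-3-en-1-one; 3 but-3-en-2-one (methyl vinyl ketone)
Product: 5 (S)-4a,5-dimethyl-4,4a,7,8-tetrahydronaphthalen-2(3H)-one, via Michael adduct 4 (not isolated)
Conditions: squaramide catalyst Q (10 mol %; Q = 3-{[3,5-bis(trifluoromethyl)benzyl]amino}-4-[(9-deoxy-epi-quinin-9-yl or 9-deoxy-epi-quinidin-9-yl)amino]cyclobut-3-ene-1,2-dione, as the pseudo-enantiomer that delivers the S adduct), 3 (2 equiv), toluene, −20 °C; then pyrrolidine (0.3 equiv), AcOH (0.3 equiv), 4 Å MS, 50 °C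
Reagents that add atoms: none
Why: Proposed new method: the quinuclidine nitrogen of Q reversibly removes the doubly activated (allylic and α-carbonyl) C–H of 2 to give an achiral dienolate held as a chiral ammonium ion pair while the squaramide N–H pair binds and activates the vinyl ketone, the dienolate attacks through its α-carbon (largest HOMO coefficient, kinetic site) on one enantiotopic face to create the quaternary C5 stereocentre (S) in a dynamic kinetic asymmetric Michael addition, and pyrrolidinium acetate then closes ring A by enamine aldol condensation onto the ring ketone; the closest known reaction types are bifunctional Brønsted-base/hydrogen-bond-catalysed α-selective Michael additions of transient dienolates of β,γ-unsaturated ketones to nitroalkenes and other doubly activated acceptors and the amine-catalysed Robinson annulation (Hajos–Parrish–Eder–Sauer–Wiechert type), neither yet shown for a simple vinyl ketone with an α-methyl cyclic β,γ-enone nor telescoped into a deconjugative annulation.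

Step 3
Reactants: 5 (S)-4a,5-dimethyl-4,4a,7,8-tetrahydronaphthalen-2(3H)-one
Product: 6 (4aS,5S,6S)-6-hydroxy-4a,5-dimethyl-4,4a,5,6,7,8-hexahydronaphthalen-2(3H)-one
Conditions: 9-mesityl-10-methylacridinium tetrafluoroborate (5 mol %), PhSSPh (10 mol %), MeCN/H2O (9:1), 450 nm LEDs, rt
Reagents that add atoms: water, O
Why: the excited acridinium oxidises only the electron-rich trisubstituted C3=C4 alkene to its radical cation, water adds at the less substituted C3 and the thiol hydrogen-atom donor reduces the tertiary C4 radical, both from the face opposite the axial C5 methyl, giving 3S (equatorial OH) and 4S (methyl cis to the C5 methyl) (photoredox anti-Markovnikov alkene hydration).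

Step 4
Reactants: 6 (4aS,5S,6S)-6-hydroxy-4a,5-dimethyl-4,4a,5,6,7,8-hexahydronaphthalen-2(3H)-one
Product: 7 (4aS,5S,6S)-3,6-dihydroxy-4a,5-dimethyl-4,4a,5,6,7,8-hexahydronaphthalen-2(3H)-one (mixture of epimers at the new carbinol, C7 in the target labelling)
Conditions: LiN(SiMe3)2 (2.3 equiv), THF, −78 °C; (±)-3-phenyl-2-(phenylsulfonyl)oxaziridine (1.3 equiv), −78 °C; AcOH
Reagents that add atoms: 3-phenyl-2-(phenylsulfonyl)oxaziridine, O=S(=O)(c1ccccc1)N1OC1c1ccccc1
Why: kinetic α′-deprotonation of the enone (the C3–OH rides as its lithium alkoxide) gives the cross-conjugated enolate, which is hydroxylated at C7 by electrophilic oxygen transfer (Davis oxaziridine enolate hydroxylation); the C7 configuration is irrelevant because it is oxidised in step 6.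

Step 5
Reactants: 7 (4aS,5S,6S)-3,6-dihydroxy-4a,5-dimethyl-4,4a,5,6,7,8-hexahydronaphthalen-2(3H)-one
Product: 8 (4aS,5S,6S)-2-methoxy-4a,5-dimethyl-3,4,4a,5,6,7-hexahydronaphthalene-3,6-diol (C3 epimers; dienol ether C8(OMe)=C9–C10=C1 in the target labelling)
Conditions: 2,2-dimethoxypropane (5 equiv), TsOH·H2O (2 mol %), MeOH/DMF, rt; Et3N quench
Reagents that add atoms: 2,2-dimethoxypropane, COC(C)(C)OC
Why: acid-catalysed transketalisation and loss of methanol toward C1 converts the conjugated enone into its extended dienol methyl ether (dienol ether formation as used for 3-alkoxy-3,5-diene steroids), which masks C8 and makes the C7 carbinol allylic; no defined stereocentre is touched.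

Step 6
Reactants: 8 (4aS,5S,6S)-2-methoxy-4a,5-dimethyl-3,4,4a,5,6,7-hexahydronaphthalene-3,6-diol
Product: 9 (7S,8S,8aS)-7-hydroxy-3-methoxy-8,8a-dimethyl-6,7,8,8a-tetrahydronaphthalen-2(1H)-one
Conditions: activated MnO2 (15 equiv), K2CO3, CH2Cl2, rt
Reagents that add atoms: none
Why: MnO2 oxidises the allylic C7 carbinol but not the saturated secondary C3–OH (chemoselective allylic alcohol oxidation), giving a C7 ketone that cannot tautomerise to a diosphenol because C8 is locked as the enol ether.

Step 7
Reactants: 9 (7S,8S,8aS)-7-hydroxy-3-methoxy-8,8a-dimethyl-6,7,8,8a-tetrahydronaphthalen-2(1H)-one; 10 2-bromoprop-2-en-1-ol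
Product: 13 (3S,4aS,5S,6S)-3,6-dihydroxy-3-(3-hydroxyprop-1-en-2-yl)-4a,5-dimethyl-4,4a,5,6-tetrahydronaphthalen-2(3H)-one, via dilithio reagent 11 (not isolated), via dienol ether adduct 12 (not isolated)
Conditions: 10 (3.3 equiv), nBuLi (3.3 equiv) then tBuLi (6.6 equiv), Et2O, −78 → 0 °C; 9, THF, −78 °C; H2O; crude 12, DDQ (1.05 equiv), acetone/H2O (20:1), 0 °C
Reagents that add atoms: water, O
Why: the alkenyllithium adds 1,2 to the C7 ketone from the convex face opposite the axial C5 methyl (equatorial attack on a ketone with a 1,3-axial methyl), placing the new C7–OH syn to the C5 methyl (7S), and DDQ then removes hydride from C2 of the dienol ether so that hydrolysis of the oxocarbenium ion gives the 1,9-dien-8-one (DDQ dehydrogenation of a dienol ether to the linear dienone).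

Step 8
Reactants: 13 (3S,4aS,5S,6S)-3,6-dihydroxy-3-(3-hydroxyprop-1-en-2-yl)-4a,5-dimethyl-4,4a,5,6-tetrahydronaphthalen-2(3H)-one
Product: 14 2-[(2S,7S,8S,8aS)-2,7-dihydroxy-8,8a-dimethyl-3-oxo-1,2,3,7,8,8a-hexahydronaphthalen-2-yl]prop-2-en-1-yl acetate
Conditions: Ac2O (1.1 equiv), pyridine, CH2Cl2, −20 °C
Reagents that add atoms: acetic anhydride, CC(=O)OC(C)=O
Why: the unhindered primary allylic hydroxyl is acetylated far faster than the secondary C3–OH next to the methyl-bearing C4 and the tertiary C7–OH (selective acylation of a primary alcohol).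

Step 9
Reactants: 15 (E)-2-methylbut-2-enoic acid (tiglic acid)
Product: 16 (R)-2-methylbutanoic acid
Conditions: Ru(OAc)2[(R)-H8-BINAP] (0.5 mol %), H2 (4 atm), MeOH, rt
Reagents that add atoms: none
Why: carboxylate-directed enantioface-selective hydrogenation of an α,β-unsaturated acid by a BINAP-type ruthenium dicarboxylate (Noyori-type asymmetric hydrogenation) sets the side-chain stereocentre as R.

Step 10
Reactants: 16 (R)-2-methylbutanoic acid
Product: 17 (R)-2-methylbutan-1-ol
Conditions: LiAlH4, Et2O, 0 °C → rt; H2O/NaOH work-up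
Reagents that add atoms: none
Why: hydride reduction of the carboxylic acid to the primary alcohol (LiAlH4 reduction) leaves the α-stereocentre untouched.

Step 11
Reactants: 17 (R)-2-methylbutan-1-ol; 18 2-(triphenyl-λ5-phosphanylidene)propanal
Product: 20 (2E,4R)-2,4-dimethylhex-2-enal, via aldehyde 19 (not isolated)
Conditions: TEMPO (1 mol %), KBr (10 mol %), NaOCl, NaHCO3 (pH 9), CH2Cl2/H2O, 0 °C; dried CH2Cl2 layer, then 18 (1.2 equiv), 40 °C
Reagents that add atoms: none
Why: nitroxyl-catalysed hypochlorite oxidation (Anelli oxidation) gives the α-chiral aldehyde without enolisation, and the stabilised formyl ylide converts it under non-basic conditions into the (E)-trisubstituted enal (Wittig olefination) with the stereocentre preserved.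

Step 12
Reactants: 20 (2E,4R)-2,4-dimethylhex-2-enal; 21 2-(diethoxyphosphoryl)acetic acid
Product: 22 (2E,4E,6R)-4,6-dimethylocta-2,4-dienoic acid
Conditions: 21 (1.3 equiv), nBuLi (2.6 equiv), THF, −78 → 0 °C; 20, 0 °C → rt; 1 M HCl
Reagents that add atoms: none
Why: the dianion of the phosphonoacetic acid olefinates the enal directly to the (2E)-dienoic acid (Horner–Wadsworth–Emmons reaction), avoiding the amine and heat of a Doebner condensation that could racemise C6′ through a dienamine.

Step 13
Reactants: 14 2-[(2S,7S,8S,8aS)-2,7-dihydroxy-8,8a-dimethyl-3-oxo-1,2,3,7,8,8a-hexahydronaphthalen-2-yl]prop-2-en-1-yl acetate; 22 (2E,4E,6R)-4,6-dimethylocta-2,4-dienoic acid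
Product: 23 (1S,2S,7S,8aS)-7-[3-(acetyloxy)prop-1-en-2-yl]-7-hydroxy-1,8a-dimethyl-6-oxo-1,2,6,7,8,8a-hexahydronaphthalen-2-yl (2E,4E,6R)-4,6-dimethylocta-2,4-dienoate (CNP0160850.1)
Conditions: DCC (1.3 equiv), DMAP (0.2 equiv), CH2Cl2, 0 °C → rt
Reagents that add atoms: none
Why: carbodiimide/DMAP acylation (Steglich esterification) of the secondary allylic C3–OH proceeds with retention because the C3–O bond is not broken, while the tertiary C7–OH is too hindered to react.

**Compound list**
1 | 2,3-dimethylcyclohex-2-en-1-one | CC1=C(C)C(=O)CCC1 | starting material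
2 | rac-2,3-dimethylcyclohex-3-en-1-one | CC1C(=O)CCC=C1C | intermediate
3 | but-3-en-2-one (methyl vinyl ketone) | CC(=O)C=C | starting material
4 | (S)-2,3-dimethyl-2-(3-oxobutyl)cyclohex-3-en-1-one | CC(=O)CC[C@]1(C)C(=O)CCC=C1C | intermediate
5 | (S)-4a,5-dimethyl-4,4a,7,8-tetrahydronaphthalen-2(3H)-one | O=C1CC[C@]2(C)C(=C1)CCC=C2C | intermediate
6 | (4aS,5S,6S)-6-hydroxy-4a,5-dimethyl-4,4a,5,6,7,8-hexahydronaphthalen-2(3H)-one | O=C1CC[C@]2(C)C(=C1)CC[C@H](O)[C@H]2C | intermediate
7 | (4aS,5S,6S)-3,6-dihydroxy-4a,5-dimethyl-4,4a,5,6,7,8-hexahydronaphthalen-2(3H)-one (C3 epimers) | O=C1C(O)C[C@]2(C)C(=C1)CC[C@H](O)[C@H]2C | intermediate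
8 | (4aS,5S,6S)-2-methoxy-4a,5-dimethyl-3,4,4a,5,6,7-hexahydronaphthalene-3,6-diol (C3 epimers) | COC=1C(O)C[C@]2(C)C(C=1)=CC[C@H](O)[C@H]2C | intermediate
9 | (7S,8S,8aS)-7-hydroxy-3-methoxy-8,8a-dimethyl-6,7,8,8a-tetrahydronaphthalen-2(1H)-one | COC=1C(=O)C[C@]2(C)C(C=1)=CC[C@H](O)[C@H]2C | intermediate
10 | 2-bromoprop-2-en-1-ol | OCC(Br)=C | starting material
11 | lithium 2-lithioprop-2-en-1-olate | [Li]OCC([Li])=C | intermediate
12 | (3S,4aS,5S,6S)-3-(3-hydroxyprop-1-en-2-yl)-2-methoxy-4a,5-dimethyl-3,4,4a,5,6,7-hexahydronaphthalene-3,6-diol | COC=1[C@@](O)(C(=C)CO)C[C@]2(C)C(C=1)=CC[C@H](O)[C@H]2C | intermediate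
13 | (3S,4aS,5S,6S)-3,6-dihydroxy-3-(3-hydroxyprop-1-en-2-yl)-4a,5-dimethyl-4,4a,5,6-tetrahydronaphthalen-2(3H)-one | C=C(CO)[C@@]1(O)C[C@]2(C)C(=CC1=O)C=C[C@H](O)[C@H]2C | intermediate
14 | 2-[(2S,7S,8S,8aS)-2,7-dihydroxy-8,8a-dimethyl-3-oxo-1,2,3,7,8,8a-hexahydronaphthalen-2-yl]prop-2-en-1-yl acetate | C=C(COC(C)=O)[C@@]1(O)C[C@]2(C)C(=CC1=O)C=C[C@H](O)[C@H]2C | intermediate
15 | (E)-2-methylbut-2-enoic acid (tiglic acid) | C/C=C(\C)C(O)=O | starting material
16 | (R)-2-methylbutanoic acid | OC(=O)[C@H](C)CC | intermediate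
17 | (R)-2-methylbutan-1-ol | OC[C@H](C)CC | intermediate
18 | 2-(triphenyl-λ5-phosphanylidene)propanal | CC(C=O)=P(c1ccccc1)(c1ccccc1)c1ccccc1 | starting material
19 | (R)-2-methylbutanal | O=C[C@H](C)CC | intermediate
20 | (2E,4R)-2,4-dimethylhex-2-enal | O=C/C(C)=C/[C@H](C)CC | intermediate
21 | 2-(diethoxyphosphoryl)acetic acid | CCOP(=O)(CC(=O)O)OCC | starting material
22 | (2E,4E,6R)-4,6-dimethylocta-2,4-dienoic acid | OC(=O)/C=C/C(C)=C/[C@H](C)CC | intermediate
23 | (1S,2S,7S,8aS)-7-[3-(acetyloxy)prop-1-en-2-yl]-7-hydroxy-1,8a-dimethyl-6-oxo-1,2,6,7,8,8a-hexahydronaphthalen-2-yl (2E,4E,6R)-4,6-dimethylocta-2,4-dienoate | C=C(COC(C)=O)[C@@]1(O)C[C@]2(C)C(=CC1=O)C=C[C@H](OC(=O)/C=C/C(C)=C/[C@H](C)CC)[C@H]2C | target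

**Step count and risks**
Total: 13 steps. Longest linear sequence: 9 steps (steps 1 to 8, then 13); the acid 22 is made in a 4-step branch (steps 9 to 12).

The three steps most likely to fail:

Step 2 (the proposed new annulation). Likely failures are base-catalysed reconjugation of 2 to unreactive 1, γ- instead of α-attack, or low enantioselectivity; which pseudo-enantiomer of Q gives (S)-5 is settled by comparison with 5 made as follows. The fallback uses known chemistry, sets out from 3 and returns at 5. Methyl vinyl ketone 3 is added to commercial 2-methylcyclohexane-1,3-dione F1 (Et3N, rt) to give 2-methyl-2-(3-oxobutyl)cyclohexane-1,3-dione F2. D-Proline (or one of the established amino-amide catalysts of the same sense) then effects the Hajos–Parrish–Eder–Sauer–Wiechert aldol condensation to (R)-8a-methyl-3,4,8,8a-tetrahydronaphthalene-1,6(2H,7H)-dione F3, enriched by crystallisation. The more electrophilic saturated ketone is methylated chemoselectively with MeCeCl2 (from MeLi and CeCl3, THF, −78 °C) to give (4aR)-5-hydroxy-4a,5-dimethyl-4,4a,5,6,7,8-hexahydronaphthalen-2(3H)-one F4. Acid-catalysed dehydration (TsOH, toluene, 80 °C, thermodynamic endocyclic alkene) gives 5. This costs two extra steps, and C5 is still set by an organocatalytic asymmetric step.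

Step 3 (photoredox hydration). Likely failures are incomplete facial control at C3/C4 or thiyl-radical side reactions with the enone. The fallback sets out from 5 and returns at 6. Treatment with 9-BBN (3 equiv, THF, 65 °C) then NaOH/H2O2 reduces the enone carbonyl and hydroborates the C3=C4 alkene syn from the face opposite the C5 methyl, giving (4aS,5S,6S)-4a,5-dimethyl-2,3,4,4a,5,6,7,8-octahydronaphthalene-2,6-diol F5. MnO2 then re-oxidises only the allylic C8 carbinol to give 6.

Step 7 (alkenyl addition and DDQ unmasking). Likely failures are enolisation of the ketone by the basic dianion or poor behaviour of the dilithio reagent. The fallback sets out from 9 and returns at 13. Commercial isopropenylmagnesium bromide (CH2=C(CH3)MgBr) with CeCl3 in THF at −78 °C adds to the C7 ketone with the same facial preference to give (3S,4aS,5S,6S)-2-methoxy-4a,5-dimethyl-3-(prop-1-en-2-yl)-3,4,4a,5,6,7-hexahydronaphthalene-3,6-diol F6. This is oxidised crude with DDQ in wet acetone to (3S,4aS,5S,6S)-3,6-dihydroxy-4a,5-dimethyl-3-(prop-1-en-2-yl)-4,4a,5,6-tetrahydronaphthalen-2(3H)-one F7. Allylic hydroxylation of the isopropenyl methyl group with SeO2 (cat.)/t-BuOOH in CH2Cl2 then gives 13.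

**Further compounds**
F1 | step 2 | 2-methylcyclohexane-1,3-dione | CC1C(=O)CCCC1=O
F2 | step 2 | 2-methyl-2-(3-oxobutyl)cyclohexane-1,3-dione | CC(=O)CCC1(C)C(=O)CCCC1=O
F3 | step 2 | (R)-8a-methyl-3,4,8,8a-tetrahydronaphthalene-1,6(2H,7H)-dione | O=C1CC[C@]2(C)C(=C1)CCCC2=O
F4 | step 2 | (4aR)-5-hydroxy-4a,5-dimethyl-4,4a,5,6,7,8-hexahydronaphthalen-2(3H)-one | O=C1CC[C@]2(C)C(=C1)CCCC2(C)O
F5 | step 3 | (4aS,5S,6S)-4a,5-dimethyl-2,3,4,4a,5,6,7,8-octahydronaphthalene-2,6-diol | OC1CC[C@]2(C)C(=C1)CC[C@H](O)[C@H]2C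
F6 | step 7 | (3S,4aS,5S,6S)-2-methoxy-4a,5-dimethyl-3-(prop-1-en-2-yl)-3,4,4a,5,6,7-hexahydronaphthalene-3,6-diol | COC=1[C@@](O)(C(C)=C)C[C@]2(C)C(C=1)=CC[C@H](O)[C@H]2C
F7 | step 7 | (3S,4aS,5S,6S)-3,6-dihydroxy-4a,5-dimethyl-3-(prop-1-en-2-yl)-4,4a,5,6-tetrahydronaphthalen-2(3H)-one | C=C(C)[C@@]1(O)C[C@]2(C)C(=CC1=O)C=C[C@H](O)[C@H]2C
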